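## Analysis of the target

The target 23 is an isoflavan: a chroman (ring A fused to the oxygen heterocycle, ring C) that carries ring B on C3. Ring A has a free hydroxyl on C7 and a 3-hydroxy-3-methylbutyl chain on C8. Ring B is a 2',4'-dihydroxyphenyl ring with a 1,1-dimethylallyl group on C5', so a quaternary benzylic carbon sits next to the C4' hydroxyl. C3 is the only stereocentre and is R. It lies between the methylenes C2 and C4 and is configurationally stable in the chroman, but it can epimerise in any precursor in which C2 is a carbonyl carbon. Both aromatic rings are resorcinol-type and oxidise easily as phenolates. Acid would close the tertiary alcohol onto O7 as a 2,2-dimethyldihydropyran ring and the terminal alkene onto O4' as a dihydrobenzofuran, and the alkene rules out hydrogenation and hydrogenolysis. The difficulty is therefore to set one benzylic stereocentre without hydrogenating an alkene and to finish under conditions that are neither acidic nor reductive. The strategy rests on this feature: once O1–C2 and C4–C4a are cut, ring A is a 2-alkylresorcinol whose C4 and C6 are equivalent by symmetry and activated by both hydroxyls, and the unit C4–C3–C2 with ring B on C3 is the skeleton of a 2-arylacrolein (C4 the methylene terminus, C2 the formyl carbon).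

## Retrosynthetic reasoning

**23 to 22.** The last operation removes two silyl groups from the ring B phenols with fluoride. Silyl ethers are chosen because their cleavage needs neither acid nor hydrogen, so the tertiary alcohol, the alkene and the free phenols are not put at risk.

**22 to 21 to 20.** The O1–C2 aryl ether bond is cut to give diol 21, in which the ortho phenol of ring A and a primary alcohol are in place for a redox-condensation etherification that does not touch C3. Diol 21 comes from lactol 20 by hydride reduction. The open diol is preferred to a direct ionic deoxygenation of 20, because that would pass through an oxocarbenium ion next to the benzylic C3–H and open a path to the 4H-chromene and so to racemisation.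

**20 to 7 and 18.** This is the key disconnection. It cuts C4–C4a and the hemiacetal bond O1–C2, and leads to unprotected resorcinol 7 and 2-arylacrolein 18. It is made here because both bonds end on ring A, whose symmetry removes any regiochemical question, and because 18 is flat at C3, so the stereocentre can be created in the same operation by protonation. The forward reaction has to join C4 of 7 to the methylene of 18, protonate the resulting enamine on one face under control of a chiral primary amine catalyst, and trap the aldehyde 19 as lactol 20 before it can enolise.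

**18 to 16 to 15 to 14.** The exocyclic methylene of 18 is removed to give arylacetaldehyde 16. The forward step is a Mannich methylenation through base 17. Aldehyde 16 comes by hydrolysis of enol ether 15, the one-carbon Wittig homologue of benzaldehyde 14.

**14 to 13 to 11 to 10 to 8 and 9.** The bond from C5' to the quaternary carbon is cut by an aromatic Claisen transform: phenol 13 comes from prenyl ether 11 through dienone 12, with allylic inversion giving the 1,1-dimethylallyl group. The hydroxyl ortho to the formyl group must be silylated before the rearrangement (10 to 11), so that the shift goes to C5 and not to the carbon between the two oxygens. Ether 10 is the selective O-alkylation product of 8 with 9.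

**7 to 5 to 3 to 1 and 2.** The two C–CH3 bonds of the tertiary alcohol are cut to give lactone 5, which takes up two methyl nucleophiles through ketone 6 and releases the second phenol. Lactone 5 comes from dione ester 3 by dehydrogenation through resorcinol 4, and 3 is the Michael adduct of 1 and 2. A carbon substituent between the hydroxyls of a resorcinol is hard to introduce by electrophilic substitution, whereas C2 of dione 1 is its only nucleophilic carbon.

## Alternatives that were turned down

**Alternative 1:** Here C3–C1' and C4–C4a are disconnected and C3 and C4 come from a vinyl boron unit. In the forward step, ring B aryllithium A1 adds to vinylboronic acid pinacol ester A2, and the ate complex is coupled with ring A aryl bromide A3 by a palladium catalyst carrying a chiral ferrocenyl bisphosphine. Ring B shifts from boron to C3 and reductive elimination forms C4–C4a, giving (R)-boronate A4.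
- For: three fragments are joined in one enantioselective event, and the stereocentre is held as a C–B bond that cannot epimerise. On this point it is stronger than the chosen route, which passes through an enolisable aldehyde.
- Against: C2 is still missing, so the hindered benzylic boronate needs a one-carbon homologation and an oxidation before ring C can be closed; the key step closes no ring.
- Against: A1 cannot carry silyl ethers ortho to lithium because they migrate to carbon, so acetal protection is used, and its acidic removal at the end endangers both the tertiary alcohol next to O7 and the alkene next to O4'.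
- Against: both the migrating aryl group and the electrophile are ortho-substituted, which slows the metallate shift, and three kinds of protecting group are needed.
- In its place the chosen route closes ring C in the C–C bond-forming step, uses ring A unprotected, needs one kind of protecting group and ends with fluoride only.

**Alternative 2:** The two aryl–carbon bonds to the C5 side chains are disconnected, leading back to bis-ether A5 of a preformed (R)-isoflavan. Heating A5 triggers two aromatic Claisen rearrangements: the 1,1-dimethylallyl ether on O7 arrives at C8 as a prenyl group, and the prenyl ether on O4' arrives at C5' as the 1,1-dimethylallyl group, giving A6.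
- For: the economy of the step, and the fact that C3 could be set earlier by asymmetric hydrogenation of a C3–C4 alkene while no side-chain alkene is present. That is better-established stereocontrol than the protonation relied on here.
- Against: the key step makes neither the ring nor the stereocentre, so the whole core needs its own synthesis.
- Against: two regiochemical choices (C8 against C6, C5' against C3') are made at once on a late intermediate.
- Against, and decisive: the prenyl group of A6 must then be hydrated to the tertiary alcohol next to a free phenol and in the presence of a second alkene. Any Markovnikov hydration would either engage both alkenes or let O7 capture the activated tertiary carbon to give the cyclic ether.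
- The chosen route brings the tertiary alcohol in from lactone 5 and carries out the same Claisen rearrangement early, on simple ether 11, where only one regiochemical question arises.

**Alternative 3:** Here C3–C4 and O1–C2 are disconnected. Ring A becomes an ortho-quinone methide released by mild base from sulfone A7, and ring B becomes arylacetaldehyde A8. The enamine of A8 with a diarylprolinol silyl ether catalyst adds to the quinone methide and the phenol closes onto the aldehyde carbon, giving lactol A9.
- For: it builds the same ring, the same number of bonds and the same kind of lactol as the chosen route, saves the methylenation of the ring B aldehyde, and sets C3 in a C–C bond-forming step on a shielded enamine face. That control element is better understood than enantioselective protonation, so it is stronger on this point.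
- Against: ring A loses its symmetry advantage. A7 needs a one-carbon handle at C4 and protection of only one of two equivalent hydroxyls, which costs several steps.
- Against: the alkoxy group para to the methide carbon stabilises the quinone methide and lowers its electrophilicity towards an arylacetaldehyde enamine that is a weak nucleophile, and the base that releases the quinone methide can racemise the α-aryl aldehyde before it closes.
- The end game is of equal length. The chosen route offers instead a ring A partner (7) made in three steps and used without any protecting group or handle.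

Key step: step 11

Assumption: the (S)-configured diamine salt is taken to protonate the enamine on the face that gives (3R); if the sense is the opposite, its enantiomer (from D-tert-leucine) is used under the same conditions.

## Route

Step 1
Reactants: 1 cyclohexane-1,3-dione; 2 methyl acrylate
Product: 3 methyl 3-(2,6-dioxocyclohexyl)propanoate
Conditions: NaOMe (0.2 equiv), MeOH, reflux
Reagents that add atoms: none
Why: Michael addition; the enolate of 1 is carbon-nucleophilic only at C2, which puts the three-carbon chain between the two oxygens, and one equivalent of 2 limits a second alkylation.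

Step 2
Reactants: 3 methyl 3-(2,6-dioxocyclohexyl)propanoate
Product: 5 5-hydroxychroman-2-one, via methyl 3-(2,6-dihydroxyphenyl)propanoate 4 (not isolated)
Conditions: 10% Pd/C, p-cymene, reflux, N2 sweep
Reagents that add atoms: none
Why: Catalytic dehydrogenation of the enolised 1,3-dione removes one molecule of hydrogen and tautomerisation gives resorcinol 4, in which one phenol should acylate at this temperature with loss of methanol to the six-membered lactone. Any 4 that remains would converge on the same product in step 3.

Step 3
Reactants: 5 5-hydroxychroman-2-one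
Product: 7 2-(3-hydroxy-3-methylbutyl)benzene-1,3-diol, via 4-(2,6-dihydroxyphenyl)butan-2-one 6 (not isolated)
Conditions: MeMgBr (5 equiv), THF, 0 °C to rt; aq. NH4Cl
Reagents that add atoms: methylmagnesium bromide, C[Mg]Br
Why: Grignard addition; after deprotonation of the phenol the aryl ester is opened to ketone 6 with release of the second phenoxide, and a second addition gives the tertiary alcohol. The buffered work-up avoids acid-induced cyclisation of the alcohol onto a phenol.

Step 4
Reactants: 8 2,4-dihydroxybenzaldehyde; 9 prenyl bromide (1-bromo-3-methylbut-2-ene)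
Product: 10 2-hydroxy-4-[(3-methylbut-2-en-1-yl)oxy]benzaldehyde
Conditions: K2CO3 (1.1 equiv), acetone, reflux
Reagents that add atoms: none
Why: Williamson etherification; the C4 hydroxyl is the more acidic one and is not hydrogen-bonded to the formyl group, so it should be alkylated first.

Step 5
Reactants: 10 2-hydroxy-4-[(3-methylbut-2-en-1-yl)oxy]benzaldehyde
Product: 11 2-(tert-butyldimethylsilyloxy)-4-[(3-methylbut-2-en-1-yl)oxy]benzaldehyde
Conditions: TBSCl, imidazole, DMF, rt
Reagents that add atoms: tert-butyldimethylsilyl chloride, CC(C)(C)[Si](C)(C)Cl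
Why: Silylation of the phenol; it breaks the chelate to the formyl group, which would favour rearrangement towards C3, and places a bulky group next to C3.

Step 6
Reactants: 11 2-(tert-butyldimethylsilyloxy)-4-[(3-methylbut-2-en-1-yl)oxy]benzaldehyde
Product: 13 2-(tert-butyldimethylsilyloxy)-4-hydroxy-5-(2-methylbut-3-en-2-yl)benzaldehyde, via ortho-dienone 12 (not isolated)
Conditions: PhNEt2, 190 °C, sealed tube, Ar
Reagents that add atoms: none
Why: Aromatic Claisen rearrangement; the [3,3] shift joins the ring carbon ortho to the ether oxygen to the dimethyl-substituted alkene terminus, which gives the 1,1-dimethylallyl group, and dienone 12 enolises to the phenol. C5 should be preferred over C3, which is flanked by two oxygen substituents, one of them a bulky silyl ether, and the amine solvent suppresses acid-catalysed secondary reactions of the product.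

Step 7
Reactants: 13 2-(tert-butyldimethylsilyloxy)-4-hydroxy-5-(2-methylbut-3-en-2-yl)benzaldehyde
Product: 14 2,4-bis(tert-butyldimethylsilyloxy)-5-(2-methylbut-3-en-2-yl)benzaldehyde
Conditions: TBSCl, imidazole, DMAP (cat.), DMF, 50 °C
Reagents that add atoms: tert-butyldimethylsilyl chloride, CC(C)(C)[Si](C)(C)Cl
Why: Silylation of the phenol; the hydroxyl is acidic (para to formyl) but hindered by the neighbouring quaternary carbon, hence the nucleophilic catalyst and gentle warming.

Step 8
Reactants: 14 2,4-bis(tert-butyldimethylsilyloxy)-5-(2-methylbut-3-en-2-yl)benzaldehyde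
Product: 15 1-(2-methoxyethenyl)-2,4-bis(tert-butyldimethylsilyloxy)-5-(2-methylbut-3-en-2-yl)benzene (E/Z mixture)
Conditions: [Ph3PCH2OMe]Cl, NaN(SiMe3)2, THF, −78 to 0 °C
Reagents that add atoms: (methoxymethyl)triphenylphosphonium chloride, COC[P+](c1ccccc1)(c1ccccc1)c1ccccc1.[Cl-]
Why: Wittig reaction for one-carbon homologation; an amide base is used in place of an alkoxide because aryl silyl ethers ortho and para to a formyl group are cleaved by alkoxides. The alkene geometry is of no consequence.

Step 9
Reactants: 15 1-(2-methoxyethenyl)-2,4-bis(tert-butyldimethylsilyloxy)-5-(2-methylbut-3-en-2-yl)benzene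
Product: 16 2-[2,4-bis(tert-butyldimethylsilyloxy)-5-(2-methylbut-3-en-2-yl)phenyl]acetaldehyde
Conditions: 2 M aq. HCl, THF, rt; used without storage
Reagents that add atoms: water, O
Why: Enol ether hydrolysis; aryl silyl ethers on this electron-rich ring should tolerate dilute acid, and with no free phenol next to the alkene nothing can cyclise.

Step 10
Reactants: 16 2-[2,4-bis(tert-butyldimethylsilyloxy)-5-(2-methylbut-3-en-2-yl)phenyl]acetaldehyde
Product: 18 2-[2,4-bis(tert-butyldimethylsilyloxy)-5-(2-methylbut-3-en-2-yl)phenyl]prop-2-enal, via Mannich base 17 (not isolated)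
Conditions: [CH2=NMe2]I, Et3N, CH2Cl2, rt; kept cold in solution
Reagents that add atoms: dimethylmethyleneiminium iodide, C=[N+](C)C.[I-]
Why: Mannich reaction of the enolisable arylacetaldehyde followed by base-induced elimination of dimethylamine from 17 (E1cB) gives the α-methylene aldehyde. The ortho silyloxy group twists the aryl ring out of conjugation, which should slow dimerisation.

Step 11
Reactants: 7 2-(3-hydroxy-3-methylbutyl)benzene-1,3-diol; 18 2-[2,4-bis(tert-butyldimethylsilyloxy)-5-(2-methylbut-3-en-2-yl)phenyl]prop-2-enal
Product: 20 (3R)-3-[2,4-bis(tert-butyldimethylsilyloxy)-5-(2-methylbut-3-en-2-yl)phenyl]-8-(3-hydroxy-3-methylbutyl)chromane-2,7-diol (C2 anomers), via ring-open aldehyde 19 (not isolated)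
Conditions: (S)-N1,N1-diethyl-3,3-dimethylbutane-1,2-diamine·TfOH (20 mol%), 7 (3 equiv), CHCl3, 0 °C, slow addition of 18; cold pH 7 phosphate wash, crude 20 used at once
Reagents that add atoms: none
Why: Proposed new method: the primary amine of the catalyst condenses with 18 to an iminium ion, and C4 of 7 (ortho to one hydroxyl, para to the other) attacks its unsubstituted methylene terminus in a Friedel–Crafts alkylation that forms the C4–C4a bond and leaves a catalyst-bound enamine with ring B on the future C3. The diethylammonium group of the catalyst, held over one face of that enamine by the tert-butyl-bearing stereocentre, delivers the proton to C3 intramolecularly, so the only stereocentre is set under catalyst control, as R with the (S)-catalyst under the stated assumption. Hydrolysis, which uses the water released in the condensation, frees aldehyde 19, and the neighbouring phenol adds to it at once in a 6-exo-trig hemiacetalisation that forms O1–C2, closes ring C as lactol 20 and withdraws the enolisable aldehyde. The closest known reactions are the chiral primary amine-catalysed Friedel–Crafts alkylation of indoles with alpha-substituted acroleins that ends in enantioselective enamine protonation, and the amine-catalysed annulation of electron-rich phenols with enals to chroman-2-ols; neither has been shown for a resorcinol carbon nucleophile with a 2-arylacrolein. Regioselectivity needs no control element, because C2 of 7 carries the side chain, C4 and C6 are equivalent by symmetry and C5 is meta to both hydroxyls. Chemoselectivity rests on the reversibility of oxa-Michael addition, on the excess of 7 and the slow addition of 18 against a second alkylation at C6 of the product, and on the silyl ethers that keep ring B from acting as a nucleophile. Low temperature and a weakly acidic salt are chosen so that 20 should neither dehydrate to the 4H-chromene nor lose the tertiary alcohol.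

Step 12
Reactants: 20 (3R)-3-[2,4-bis(tert-butyldimethylsilyloxy)-5-(2-methylbut-3-en-2-yl)phenyl]-8-(3-hydroxy-3-methylbutyl)chromane-2,7-diol
Product: 21 4-[(2R)-2-[2,4-bis(tert-butyldimethylsilyloxy)-5-(2-methylbut-3-en-2-yl)phenyl]-3-hydroxypropyl]-2-(3-hydroxy-3-methylbutyl)benzene-1,3-diol
Conditions: NaBH4, THF–MeOH, 0 °C
Reagents that add atoms: none
Why: Hydride reduction of the lactol through its ring-open aldehyde tautomer 19, which should be reduced faster than it enolises, so the C3 configuration is carried into the diol. Silyl ethers on the electron-rich ring B should survive the short exposure to cold methanolic borohydride.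

Step 13
Reactants: 21 4-[(2R)-2-[2,4-bis(tert-butyldimethylsilyloxy)-5-(2-methylbut-3-en-2-yl)phenyl]-3-hydroxypropyl]-2-(3-hydroxy-3-methylbutyl)benzene-1,3-diol
Product: 22 (3R)-3-[2,4-bis(tert-butyldimethylsilyloxy)-5-(2-methylbut-3-en-2-yl)phenyl]-8-(3-hydroxy-3-methylbutyl)chroman-7-ol
Conditions: PPh3, DIAD, THF (0.01 M), 0 °C to rt
Reagents that add atoms: none
Why: Mitsunobu etherification; only the primary alcohol is activated as the alkoxyphosphonium ion and the ortho phenol displaces it in a 6-exo-tet closure that re-forms ring C without touching C3. The tertiary alcohol is inert, and the C7 hydroxyl can only react between molecules, which dilution should suppress.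

Step 14
Reactants: 22 (3R)-3-[2,4-bis(tert-butyldimethylsilyloxy)-5-(2-methylbut-3-en-2-yl)phenyl]-8-(3-hydroxy-3-methylbutyl)chroman-7-ol
Product: 23 4-[(3R)-7-hydroxy-8-(3-hydroxy-3-methylbutyl)chroman-3-yl]-6-(2-methylbut-3-en-2-yl)benzene-1,3-diol
Conditions: Bu4NF (2.5 equiv), AcOH (2.5 equiv), THF, 0 °C, Ar
Reagents that add atoms: none
Why: Fluoride desilylation of the two aryl silyl ethers; the acetic acid buffer and exclusion of air protect the resorcinol rings from oxidation as phenolates, and no acid strong enough to cyclise the tertiary alcohol or the alkene onto a phenol is present.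

## Compound list

1 | cyclohexane-1,3-dione | O=C1CCCC(=O)C1 | starting material
2 | methyl acrylate | C=CC(=O)OC | starting material
3 | methyl 3-(2,6-dioxocyclohexyl)propanoate | COC(=O)CCC1C(=O)CCCC1=O | intermediate
4 | methyl 3-(2,6-dihydroxyphenyl)propanoate | COC(=O)CCc1c(O)cccc1O | intermediate
5 | 5-hydroxychroman-2-one | O=C1CCc2c(O)cccc2O1 | intermediate
6 | 4-(2,6-dihydroxyphenyl)butan-2-one | CC(=O)CCc1c(O)cccc1O | intermediate
7 | 2-(3-hydroxy-3-methylbutyl)benzene-1,3-diol | CC(C)(O)CCc1c(O)cccc1O | intermediate
8 | 2,4-dihydroxybenzaldehyde | O=Cc1ccc(O)cc1O | starting material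
9 | prenyl bromide (1-bromo-3-methylbut-2-ene) | CC(C)=CCBr | starting material
10 | 2-hydroxy-4-[(3-methylbut-2-en-1-yl)oxy]benzaldehyde | CC(C)=CCOc1ccc(C=O)c(O)c1 | intermediate
11 | 2-(tert-butyldimethylsilyloxy)-4-[(3-methylbut-2-en-1-yl)oxy]benzaldehyde | CC(C)=CCOc1ccc(C=O)c(O[Si](C)(C)C(C)(C)C)c1 | intermediate
12 | 3-(tert-butyldimethylsilyloxy)-4-formyl-6-(2-methylbut-3-en-2-yl)cyclohexa-2,4-dien-1-one | O=C1C=C(O[Si](C)(C)C(C)(C)C)C(C=O)=CC1C(C)(C)C=C | intermediate
13 | 2-(tert-butyldimethylsilyloxy)-4-hydroxy-5-(2-methylbut-3-en-2-yl)benzaldehyde | C=CC(C)(C)c1cc(C=O)c(O[Si](C)(C)C(C)(C)C)cc1O | intermediate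
14 | 2,4-bis(tert-butyldimethylsilyloxy)-5-(2-methylbut-3-en-2-yl)benzaldehyde | C=CC(C)(C)c1cc(C=O)c(O[Si](C)(C)C(C)(C)C)cc1O[Si](C)(C)C(C)(C)C | intermediate
15 | 1-(2-methoxyethenyl)-2,4-bis(tert-butyldimethylsilyloxy)-5-(2-methylbut-3-en-2-yl)benzene (E/Z mixture) | COC=Cc1cc(C(C)(C)C=C)c(O[Si](C)(C)C(C)(C)C)cc1O[Si](C)(C)C(C)(C)C | intermediate
16 | 2-[2,4-bis(tert-butyldimethylsilyloxy)-5-(2-methylbut-3-en-2-yl)phenyl]acetaldehyde | O=CCc1cc(C(C)(C)C=C)c(O[Si](C)(C)C(C)(C)C)cc1O[Si](C)(C)C(C)(C)C | intermediate
17 | 2-[2,4-bis(tert-butyldimethylsilyloxy)-5-(2-methylbut-3-en-2-yl)phenyl]-3-(dimethylamino)propanal (racemic) | CN(C)CC(C=O)c1cc(C(C)(C)C=C)c(O[Si](C)(C)C(C)(C)C)cc1O[Si](C)(C)C(C)(C)C | intermediate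
18 | 2-[2,4-bis(tert-butyldimethylsilyloxy)-5-(2-methylbut-3-en-2-yl)phenyl]prop-2-enal | C=C(C=O)c1cc(C(C)(C)C=C)c(O[Si](C)(C)C(C)(C)C)cc1O[Si](C)(C)C(C)(C)C | intermediate
19 | (2R)-2-[2,4-bis(tert-butyldimethylsilyloxy)-5-(2-methylbut-3-en-2-yl)phenyl]-3-[2,4-dihydroxy-3-(3-hydroxy-3-methylbutyl)phenyl]propanal | C=CC(C)(C)c1cc([C@H](C=O)Cc2ccc(O)c(CCC(C)(C)O)c2O)c(O[Si](C)(C)C(C)(C)C)cc1O[Si](C)(C)C(C)(C)C | intermediate
20 | (3R)-3-[2,4-bis(tert-butyldimethylsilyloxy)-5-(2-methylbut-3-en-2-yl)phenyl]-8-(3-hydroxy-3-methylbutyl)chromane-2,7-diol (C2 anomers) | C=CC(C)(C)c1cc([C@@H]2C(O)Oc3c(ccc(O)c3CCC(C)(C)O)C2)c(O[Si](C)(C)C(C)(C)C)cc1O[Si](C)(C)C(C)(C)C | intermediate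
21 | 4-[(2R)-2-[2,4-bis(tert-butyldimethylsilyloxy)-5-(2-methylbut-3-en-2-yl)phenyl]-3-hydroxypropyl]-2-(3-hydroxy-3-methylbutyl)benzene-1,3-diol | C=CC(C)(C)c1cc([C@H](CO)Cc2ccc(O)c(CCC(C)(C)O)c2O)c(O[Si](C)(C)C(C)(C)C)cc1O[Si](C)(C)C(C)(C)C | intermediate
22 | (3R)-3-[2,4-bis(tert-butyldimethylsilyloxy)-5-(2-methylbut-3-en-2-yl)phenyl]-8-(3-hydroxy-3-methylbutyl)chroman-7-ol | C=CC(C)(C)c1cc([C@@H]2COc3c(ccc(O)c3CCC(C)(C)O)C2)c(O[Si](C)(C)C(C)(C)C)cc1O[Si](C)(C)C(C)(C)C | intermediate
23 | 4-[(3R)-7-hydroxy-8-(3-hydroxy-3-methylbutyl)chroman-3-yl]-6-(2-methylbut-3-en-2-yl)benzene-1,3-diol | C=CC(C)(C)c1cc([C@@H]2COc3c(ccc(O)c3CCC(C)(C)O)C2)c(O)cc1O | target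

## Step count and least certain steps

Total: 14 steps. Longest linear sequence: 11 steps (steps 4 to 14, from 8); the ring A branch (steps 1 to 3) joins at step 11.

**Step 11 (key step).** The most likely failure is poor facial selectivity in the protonation of an aryl-substituted enamine, whose geometry and conformation are less fixed than those of the alkyl cases. Loss of configuration can follow through re-formation of the enamine from 19 before ring closure, or through dehydration of 20 to the 4H-chromene. Slow attack by 7 would also let 18 oligomerise. The fallback is an auxiliary-controlled enolate alkylation. It sets out from aldehyde 16 and resorcinol 7 and comes back to the route at diol 21. Chlorite oxidation of 16 (NaClO2, NaH2PO4, 2-methylbut-2-ene) would give 2-[2,4-bis(tert-butyldimethylsilyloxy)-5-(2-methylbut-3-en-2-yl)phenyl]acetic acid F1, which is joined through its pivalic mixed anhydride to lithiated (R)-4-benzyloxazolidin-2-one to give N-arylacetyl imide F2. In parallel, 7 is formylated ortho to a hydroxyl (MgCl2, Et3N, paraformaldehyde) to 2,4-dihydroxy-3-(3-hydroxy-3-methylbutyl)benzaldehyde F3, both phenols are allylated (allyl bromide, K2CO3) to bis(allyl ether) aldehyde F4, the formyl group is reduced (NaBH4) to benzyl alcohol F5, and this is converted into benzyl bromide F6 (CBr4, PPh3, −20 °C, at which the tertiary alcohol should not react). The sodium enolate of F2 (NaN(SiMe3)2, THF, −78 °C) is alkylated by F6 on the face away from the benzyl group of the auxiliary, which should give (2R)-alkylated imide F7. LiBH4 then releases primary alcohol F8 and the auxiliary, and Pd(PPh3)4 (zerovalent palladium) with morpholine removes the two allyl groups to give 21.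

**Step 6.** Partial rearrangement to C3, follow-up reactions of the ortho-(1,1-dimethylallyl)phenol at high temperature (isomerisation of the side chain, closure onto the alkene, loss of the C5 unit) or thermal loss of the silyl ether next to the formyl group may lower the yield. The fallback forms the aryl–quaternary carbon bond by cross-coupling. It sets out from 8 and comes back at 14. Bromination of 8 (Br2, AcOH) would give 5-bromo-2,4-dihydroxybenzaldehyde F9, silylation of both phenols gives 5-bromo-2,4-bis(tert-butyldimethylsilyloxy)benzaldehyde F10, and a Suzuki–Miyaura coupling with prenylboronic acid pinacol ester under a Pd(OAc)2/bulky biarylphosphine system chosen for attack through the substituted allyl terminus (K3PO4, THF–H2O, 40 °C) gives 14. Any phenol that loses silicon under the basic conditions is silylated again as in step 7.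

**Step 10.** Aldehyde 16 may self-condense under the amine base, and 18 may dimerise or polymerise on concentration. The fallback avoids free 16. It sets out from enol ether 15 and comes back at 18: 15 reacts directly as the nucleophile with [CH2=NMe2]I in CH2Cl2, aqueous NaHCO3 hydrolyses the resulting oxocarbenium ion to Mannich base 17, and Et3N eliminates dimethylamine to give 18, which is kept in solution for step 11. This detour passes only through compounds already in the list (entry F0).

**Step 2.** The hydrogen released may be transferred back to the substrate and lead to deoxygenated or over-reduced material, and the dehydrogenation may stall. The fallback builds the same lactone from an aromatic ring. It sets out from 2 and comes back at 5. A Heck reaction of 2 with 2-iodo-1,3-dimethoxybenzene (Pd(OAc)2, P(o-tol)3, Et3N, DMF, 100 °C) would give methyl (E)-3-(2,6-dimethoxyphenyl)prop-2-enoate F11, hydrogenation (H2, Pd/C) gives methyl 3-(2,6-dimethoxyphenyl)propanoate F12, and BBr3 (CH2Cl2, −78 °C to rt) removes the methyl groups, after which one phenol lactonises to 5.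

**Step 13.** The phenol that must close the ring is flanked by two ortho substituents, so closure may be slow enough for the unhindered C7 hydroxyl to be alkylated between molecules or for the hydrazide to capture the activated alcohol. The fallback separates activation from closure. It sets out from 21 and comes back at 22: I2, PPh3 and imidazole (CH2Cl2, 0 °C) convert the primary alcohol into 4-[(2R)-2-[2,4-bis(tert-butyldimethylsilyloxy)-5-(2-methylbut-3-en-2-yl)phenyl]-3-iodopropyl]-2-(3-hydroxy-3-methylbutyl)benzene-1,3-diol F13, and Cs2CO3 (1.1 equiv, MeCN, 0 °C to rt, dilute) closes the ortho phenoxide onto the iodide to give 22.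

## Further compounds

F1 | step 11 | 2-[2,4-bis(tert-butyldimethylsilyloxy)-5-(2-methylbut-3-en-2-yl)phenyl]acetic acid | OC(=O)Cc1cc(C(C)(C)C=C)c(O[Si](C)(C)C(C)(C)C)cc1O[Si](C)(C)C(C)(C)C
F2 | step 11 | (R)-4-benzyl-3-{[2,4-bis(tert-butyldimethylsilyloxy)-5-(2-methylbut-3-en-2-yl)phenyl]acetyl}oxazolidin-2-one | O=C(Cc1cc(C(C)(C)C=C)c(O[Si](C)(C)C(C)(C)C)cc1O[Si](C)(C)C(C)(C)C)N1[C@H](Cc2ccccc2)COC1=O
F3 | step 11 | 2,4-dihydroxy-3-(3-hydroxy-3-methylbutyl)benzaldehyde | CC(C)(O)CCc1c(O)ccc(C=O)c1O
F4 | step 11 | 2,4-bis(allyloxy)-3-(3-hydroxy-3-methylbutyl)benzaldehyde | C=CCOc1ccc(C=O)c(OCC=C)c1CCC(C)(C)O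
F5 | step 11 | [2,4-bis(allyloxy)-3-(3-hydroxy-3-methylbutyl)phenyl]methanol | C=CCOc1ccc(CO)c(OCC=C)c1CCC(C)(C)O
F6 | step 11 | 4-[2,6-bis(allyloxy)-3-(bromomethyl)phenyl]-2-methylbutan-2-ol | C=CCOc1ccc(CBr)c(OCC=C)c1CCC(C)(C)O
F7 | step 11 | (R)-4-benzyl-3-[(2R)-3-[2,4-bis(allyloxy)-3-(3-hydroxy-3-methylbutyl)phenyl]-2-[2,4-bis(tert-butyldimethylsilyloxy)-5-(2-methylbut-3-en-2-yl)phenyl]propanoyl]oxazolidin-2-one | O=C([C@H](Cc1ccc(OCC=C)c(CCC(C)(C)O)c1OCC=C)c1cc(C(C)(C)C=C)c(O[Si](C)(C)C(C)(C)C)cc1O[Si](C)(C)C(C)(C)C)N1[C@H](Cc2ccccc2)COC1=O
F8 | step 11 | 4-{2,6-bis(allyloxy)-3-[(2R)-2-[2,4-bis(tert-butyldimethylsilyloxy)-5-(2-methylbut-3-en-2-yl)phenyl]-3-hydroxypropyl]phenyl}-2-methylbutan-2-ol | C=CC(C)(C)c1cc([C@H](CO)Cc2ccc(OCC=C)c(CCC(C)(C)O)c2OCC=C)c(O[Si](C)(C)C(C)(C)C)cc1O[Si](C)(C)C(C)(C)C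
F9 | step 6 | 5-bromo-2,4-dihydroxybenzaldehyde | O=Cc1cc(Br)c(O)cc1O
F10 | step 6 | 5-bromo-2,4-bis(tert-butyldimethylsilyloxy)benzaldehyde | O=Cc1cc(Br)c(O[Si](C)(C)C(C)(C)C)cc1O[Si](C)(C)C(C)(C)C
F0 | step 10 | none | none
F11 | step 2 | methyl (E)-3-(2,6-dimethoxyphenyl)prop-2-enoate | COC(=O)/C=C/c1c(OC)cccc1OC
F12 | step 2 | methyl 3-(2,6-dimethoxyphenyl)propanoate | COC(=O)CCc1c(OC)cccc1OC
F13 | step 13 | 4-[(2R)-2-[2,4-bis(tert-butyldimethylsilyloxy)-5-(2-methylbut-3-en-2-yl)phenyl]-3-iodopropyl]-2-(3-hydroxy-3-methylbutyl)benzene-1,3-diol | C=CC(C)(C)c1cc([C@H](CI)Cc2ccc(O)c(CCC(C)(C)O)c2O)c(O[Si](C)(C)C(C)(C)C)cc1O[Si](C)(C)C(C)(C)C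
A1 | alternative 1 | [2,4-bis(methoxymethoxy)-5-(2-methylbut-3-en-2-yl)phenyl]lithium | C=CC(C)(C)c1cc([Li])c(OCOC)cc1OCOC
A2 | alternative 1 | vinylboronic acid pinacol ester | C=CB1OC(C)(C)C(C)(C)O1
A3 | alternative 1 | 1-bromo-2,4-bis(tert-butyldimethylsilyloxy)-3-[3-methyl-3-(triethylsilyloxy)butyl]benzene | CC[Si](CC)(CC)OC(C)(C)CCc1c(O[Si](C)(C)C(C)(C)C)ccc(Br)c1O[Si](C)(C)C(C)(C)C
A4 | alternative 1 | (R)-1,2-diarylethyl pinacol boronate with boron on C3 | C=CC(C)(C)c1cc([C@@H](Cc2ccc(O[Si](C)(C)C(C)(C)C)c(CCC(C)(C)O[Si](CC)(CC)CC)c2O[Si](C)(C)C(C)(C)C)B2OC(C)(C)C(C)(C)O2)c(OCOC)cc1OCOC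
A5 | alternative 2 | (3R)-7-[(2-methylbut-3-en-2-yl)oxy]-3-{4-[(3-methylbut-2-en-1-yl)oxy]-2-(triisopropylsilyloxy)phenyl}chroman | CC(C)=CCOc1ccc([C@@H]2COc3cc(OC(C)(C)C=C)ccc3C2)c(O[Si](C(C)C)(C(C)C)C(C)C)c1
A6 | alternative 2 | (R)-8-prenyl-5'-(1,1-dimethylallyl)isoflavan-7,4'-diol 2'-triisopropylsilyl ether | C=CC(C)(C)c1cc([C@@H]2COc3c(ccc(O)c3CC=C(C)C)C2)c(O[Si](C(C)C)(C(C)C)C(C)C)cc1O
A7 | alternative 3 | 3-(allyloxy)-2-(3-hydroxy-3-methylbutyl)-6-[(4-methylphenylsulfonyl)methyl]phenol | C=CCOc1ccc(CS(=O)(=O)c2ccc(C)cc2)c(O)c1CCC(C)(C)O
A8 | alternative 3 | 2-[2,4-bis(allyloxy)-5-(2-methylbut-3-en-2-yl)phenyl]acetaldehyde | O=CCc1cc(C(C)(C)C=C)c(OCC=C)cc1OCC=C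
A9 | alternative 3 | (3R)-7-(allyloxy)-3-[2,4-bis(allyloxy)-5-(2-methylbut-3-en-2-yl)phenyl]-8-(3-hydroxy-3-methylbutyl)chroman-2-ol (C2 anomers) | C=CC(C)(C)c1cc([C@@H]2C(O)Oc3c(ccc(OCC=C)c3CCC(C)(C)O)C2)c(OCC=C)cc1OCC=C
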